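Follow the pool of chains rather than the links.

| flask | first end groups | second end groups | time | remark |
|---|---|---|---|---|
| midnight | 5.0 mM | 0.980 equiv (fed, over 1.0 min) | 80 s | all else is in the flask from the start; the feed brings no volume worth counting |
| spring | 5.0 mM (fed, over 6.0 s) | 0.980 equiv | 80 s | all else is in the flask from the start; the feed brings no volume worth counting |
| dusk | 5.0 mM | 0.980 equiv | 80 s | everything together at the start |
| noon | 5.0 mM (fed, over 1.0 min) | 0.980 equiv | 80 s | all else is in the flask from the start; the feed brings no volume worth counting |

    first end groups + second end groups ⇌ links + released group (K1 = 1.7, k1 = 29 L mol⁻¹ s⁻¹)
    first end groups + released group → side product (k2 = 3.9 L mol⁻¹ s⁻¹)
    second end groups + links → over-reaction product (k3 = 5.4 L mol⁻¹ s⁻¹)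

1. the flask that comes out highest in amount of links, in percent of the first end groups charged, or "all alike" when all lie within 1.5 percentage points (midnight / spring / dusk / noon / all alike)
2. links at the end, in percent of the first end groups charged, midnight
3. links at the end, in percent of the first end groups charged, spring
4. links at the end, in percent of the first end groups charged, dusk
5. links at the end, in percent of the first end groups charged, noon

The link-forming step merely exchanges first end groups for links, so their sum, as a fraction of the charge, is called the pool here. The side step takes a first end group from the pool and the over-reaction takes a link. In this reckoning, released group tracks links and second end groups track first end groups, so both losses go with the square of the pool.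

Which numbers must be known well? The forward constant matters little: its half-life, forward rate alone in dusk, is 4.9 s, far below the run's 80 s, so a fast pre-equilibrium holds. The equilibrium constant sets the link share of the pool under a root, so an error in it reaches that share at about a quarter. For the pool the side and over-reaction constants count as a sum, and this sum must be known well. For links the over-reaction constant is the one to know well: that step takes links directly, while the side step also removes released group and so pulls the equilibrium forward. The quick feed time counts little, while a slow feed lowers the mean age of the material by half its length.

The link share is 56.6%. The drain time, in which the pool halves, is 87.5 s. Links are then the share over one plus age per drain time: dusk 29.6%, spring 30.1%, midnight 36.0%, noon 36.0%. This cannot part the slow feeds. During a feed, however, the fed species stays low and its own step slows. Feeding second end groups leaves the side step running, and feeding first end groups leaves the over-reaction, whose constant is larger. Constant times mean age therefore favours midnight.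

The forecast named midnight, with 37% for midnight, 28.5% for spring, 28% for dusk and 33% for noon: “feeding the second end groups (midnight) does best because it keeps them scarce”. Its noon stands lower than the reckoning above.

The simulation gives midnight, with 37.4% for midnight, 28.9% for spring, 28.4% for dusk and 31.8% for noon.

At the end of midnight the drain time puts the pool at 63.6%, and the flask holds 65.0%. The gap of 9 percentage points between midnight and dusk shrinks to 0.21 points with the over-reaction struck out, and turns to −3.5 points with the falling back of links struck out; these two act together. At 20 mM, midnight's neighbour has a drain time of 21.9 s, which gives 17.2% links; the simulation gives 20.0%.

The numbers of this flask are assumed; no experiment stands behind them.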